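**Strategy.** The 6-chloro-5(16)-methylene unit is read as the ene-chlorination product of a C5=C6 olefin and the C9 carbinol as a reduced carboxyl. This exposes a γ,δ-unsaturated acid, C9(=O)–C8–C7–C6=C5, inside the oxane ring O–C4–C5–C6–C7–C8. Everything rests on making C7–C8 by an Ireland–Claisen rearrangement of a 1,4-dioxan-2-one (O–C9(=O)–C8–O–C4–C5) that carries a (Z)-2-alkoxyvinyl group on C5. In one operation this closes the dihydropyran, relays the easily set C5 carbinol configuration to quaternary C8 and to the C7 oxygen centre, and releases C9 as a carboxyl. Ring A is then annulated by a Diels–Alder reaction and the ten-membered ring closed at C9–C10 by a SmI2 aldol.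

Key step: step 7

Remark on numbering: atoms carry briarane numbers. C1–C10 form the ten-membered carbocycle (C1 quaternary with methyl C15, C10 the other fusion carbon), C11–C14 complete cyclohexane ring A, C16 is the carbon on C5, C17/C18/C19 are the lactone CH, its methyl and its carbonyl, C20 is the acetoxymethyl carbon on C11.
Assumptions: compounds 1 and 27 are taken as purchasable. Centres that are formed as mixtures and erased or corrected later (C8 in 6 and 10–12, C17 in 18–21, C2 in 25, C10 in 36) are drawn without configuration.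

Step 1
Reactants: 1 (S)-2,2-dimethyl-1,3-dioxolane-4-carbaldehyde
Product: 3 (1S)-1-[(4S)-2,2-dimethyl-1,3-dioxolan-4-yl]-1-hydroxypropan-2-one, via enol ether adduct 2 (not isolated)
Conditions: ethyl vinyl ether, t-BuLi, THF, −78 to 0 °C; then 1, −78 °C; then 0.5 M HCl, 0 °C
Reagents that add atoms: ethyl vinyl ether (C=COCC); water (O)
Why: 1,2-addition of the acyl anion equivalent 1-ethoxyvinyllithium under Felkin–Anh (non-chelate) control should give the 3,4-anti carbinol (minor syn isomer removed), and the enol ether is hydrolysed by dilute acid faster than the acetonide.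

Step 2
Reactants: 4 methyl 3-methylbut-2-enoate
Product: 5 methyl 2-diazo-3-methylbut-3-enoate
Conditions: p-ABSA (4-acetamidobenzenesulfonyl azide), DBU, MeCN, 0 °C
Reagents that add atoms: 4-acetamidobenzenesulfonyl azide (CC(=O)Nc1ccc(cc1)S(=O)(=O)N=[N+]=[N-])
Why: Regitz diazo transfer onto the DBU-generated dienolate occurs at the α-carbon with deconjugation and should give the vinyldiazoacetate, which is used cold and at once.

Step 3
Reactants: 3 (1S)-1-[(4S)-2,2-dimethyl-1,3-dioxolan-4-yl]-1-hydroxypropan-2-one; 5 methyl 2-diazo-3-methylbut-3-enoate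
Product: 6 methyl 2-{(1S)-1-[(4S)-2,2-dimethyl-1,3-dioxolan-4-yl]-2-oxopropoxy}-3-methylbut-3-enoate
Conditions: Rh2(OAc)4 (1 mol%), CH2Cl2, 23 °C, slow addition of 5
Reagents that add atoms: none
Why: rhodium carbenoid O–H insertion etherifies the base-sensitive C4 hydroxyl under neutral conditions with retention at C4; the new C8 centre forms as a mixture that is erased by enolisation in step 7.

Step 4
Reactants: 7 4-methoxybenzyl alcohol
Product: 8 (E)-1,2-dichlorovinyl 4-methoxybenzyl ether
Conditions: KH, THF, 0 °C; then trichloroethylene, 23 °C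
Reagents that add atoms: trichloroethylene (ClC=C(Cl)Cl)
Why: Greene dichlorovinyl ether synthesis, in which the alkoxide adds to dichloroacetylene formed in situ from trichloroethylene.

Step 5
Reactants: 6 methyl 2-{(1S)-1-[(4S)-2,2-dimethyl-1,3-dioxolan-4-yl]-2-oxopropoxy}-3-methylbut-3-enoate; 8 (E)-1,2-dichlorovinyl 4-methoxybenzyl ether
Product: 11 alkynyl dioxanone, via lithium alkoxyacetylide 9 (not isolated), via open-chain hydroxy ester 10 (not isolated)
Conditions: 8, n-BuLi (2.1 equiv), THF, −78 to −40 °C; MgBr2·OEt2; then 6, −78 °C; warm to 23 °C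
Reagents that add atoms: none
Why: elimination and lithiation give the alkoxyacetylide, which after transmetalation adds to the methyl ketone under Cram chelate control (magnesium bridging the ketone and the C4 ether oxygen, attack anti to the dioxolanyl group) to set C5, and the tertiary alkoxide then lactonises onto the methyl ester.

Step 6
Reactants: 11 alkynyl dioxanone
Product: 12 (Z)-enol ether dioxanone
Conditions: H2 (1 atm), Pd/CaCO3 poisoned with Pb(OAc)2 (Lindlar catalyst), quinoline, EtOAc, 23 °C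
Reagents that add atoms: none
Why: Lindlar syn-semihydrogenation of the ynol ether gives the (Z)-enol ether that will place the C7 oxygen, and the 1,1-disubstituted alkene is left alone.

Step 7
Reactants: 12 (Z)-enol ether dioxanone
Product: 15 dihydropyran acid, via silyl ketene acetal 13 (not isolated), via trimethylsilyl ester 14 (not isolated)
Conditions: LDA, TMSCl/Et3N (in situ), THF, −95 to 23 °C, then 60 °C; aqueous citric acid
Reagents that add atoms: none
Why: Deprotonation at C8 (α to the lactone carbonyl, α to the ether oxygen and allylic) and O-silylation give the cyclic silyl ketene acetal 13, whose C8=C9–O–C5–C6=C7 array undergoes a concerted suprafacial [3,3]-sigmatropic shift that breaks O–C5 and forms C7–C8. The closest known reaction type is the dioxanone-to-dihydropyran Ireland–Claisen rearrangement, here run through a dienolate and with a donor-substituted allyl terminus that should accelerate it. The 3,6-dihydro-2H-pyran ring (O, C4, C5, C6, C7, C8) is closed through a boat-like transition state enforced by the two-atom O–C4 tether, the bond forming on the face of the ketene acetal where the C5 vinyl group sits. Quaternary C8 is therefore fixed by the C5 carbinol configuration (carboxyl C9 ends cis to the C4 side chain), and C7 by the Z geometry of the enol ether, which places the PMB ether on the ring face opposite C9. The step needs bonding at C8 and no ionisation of the tertiary allylic ester; the fixed endocyclic ketene acetal geometry, silylation at −95 °C before warming and the absence of Lewis acid should secure this.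

Step 8
Reactants: 15 dihydropyran acid
Product: 16 C9 primary alcohol
Conditions: LiAlH4, THF, 0 °C
Reagents that add atoms: none
Why: hydride reduction of the hindered acid to the neopentyl alcohol; ethers, acetal and alkenes are inert.

Step 9
Reactants: 16 C9 primary alcohol
Product: 17 C9 tert-butyldiphenylsilyl ether
Conditions: TBDPSCl, imidazole, DMF, 23 °C
Reagents that add atoms: tert-butyldiphenylsilyl chloride (CC(C)(C)[Si](Cl)(c1ccccc1)c1ccccc1)
Why: silyl ether protection keeps C9 masked through acid, base and oxidants until step 21, so that no free C9 hydroxyl can translactonise with the lactone made in step 12.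

Step 10
Reactants: 17 C9 tert-butyldiphenylsilyl ether
Product: 19 C19 primary alcohol, via B-alkyl-9-BBN adduct 18 (not isolated)
Conditions: 9-BBN dimer, THF, 23 to 60 °C; then 30% H2O2, aqueous NaOAc, 0 to 23 °C
Reagents that add atoms: hydrogen peroxide (OO)
Why: anti-Markovnikov hydroboration–oxidation with the bulky borane is selective for the 1,1-disubstituted alkene over the trisubstituted ring alkene; C17 forms unselectively and is corrected in step 12.

Step 11
Reactants: 19 C19 primary alcohol
Product: 20 C7,C19-diol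
Conditions: DDQ, CH2Cl2/pH 7 buffer (10:1), 0 °C
Reagents that add atoms: none
Why: oxidative PMB cleavage through the benzylic oxocarbenium ion frees the allylic C7 hydroxyl.

Step 12
Reactants: 20 C7,C19-diol
Product: 22 cis-fused γ-lactone, via lactone epimer mixture 21 (not isolated)
Conditions: TEMPO (20 mol%), PhI(OAc)2 (2.5 equiv), CH2Cl2, 23 °C; then DBU (0.3 equiv), 23 °C
Reagents that add atoms: none
Why: nitroxyl-catalysed oxidative lactonisation (primary alcohol to aldehyde, lactol with the C7 hydroxyl, then lactone) gives the cis-fused ring, and DBU epimerisation should settle C17 in the more stable arrangement with the methyl anti to the C9 arm, which is the target configuration.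

Step 13
Reactants: 22 cis-fused γ-lactone
Product: 23 C2,C3-diol
Conditions: AcOH/H2O (4:1), 40 °C
Reagents that add atoms: none
Why: acid hydrolysis of the terminal acetonide; the TBDPS ether and the lactone survive.

Step 14
Reactants: 23 C2,C3-diol
Product: 24 C2 aldehyde
Conditions: TEMPO (10 mol%), PhI(OAc)2 (1.1 equiv), CH2Cl2, 23 °C
Reagents that add atoms: none
Why: TEMPO oxidation is selective for the primary alcohol over the secondary C3 hydroxyl.

Step 15
Reactants: 24 C2 aldehyde
Product: 25 C2 isopropenyl carbinol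
Conditions: isopropenylmagnesium bromide (3 equiv), THF, −78 °C
Reagents that add atoms: isopropenylmagnesium bromide (CC(=C)[Mg]Br)
Why: Grignard addition at −78 °C is faster at the aldehyde than at the lactone; the C2 configuration does not matter because it is oxidised next.

Step 16
Reactants: 25 C2 isopropenyl carbinol
Product: 26 α′-hydroxy enone
Conditions: MnO2 (20 equiv), CH2Cl2, 23 °C
Reagents that add atoms: none
Why: MnO2 allylic oxidation converts only the allylic C2 alcohol and gives the α′-hydroxy enone dienophile.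

Step 17
Reactants: 26 α′-hydroxy enone; 27 (1E,3E)-buta-1,3-diene-1,4-diyl diacetate
Product: 28 Diels–Alder adduct
Conditions: MgBr2·OEt2 (1.5 equiv), CH2Cl2, −20 to 23 °C
Reagents that add atoms: none
Why: Diels–Alder reaction in which the diene should add to the magnesium-chelated s-cis α′-hydroxy enone from the face anti to the pyran (C4), setting quaternary C1, while the endo rule places both acetoxy groups cis to the C2 acyl group and so sets C14 (and C11); the symmetric diene removes any regiochemical issue.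

Step 18
Reactants: 28 Diels–Alder adduct
Product: 29 C3 acetate
Conditions: Ac2O, pyridine, DMAP (cat.), CH2Cl2, 0 °C
Reagents that add atoms: acetic anhydride (CC(=O)OC(C)=O)
Why: acetylation installs the final C3 acetate and removes the chelating hydroxyl before the reduction.

Step 19
Reactants: 29 C3 acetate
Product: 30 (2R)-C2 alcohol
Conditions: NaBH4, CeCl3·7H2O, MeOH/THF, −78 to −40 °C
Reagents that add atoms: none
Why: Luche reduction of the hindered ketone should be Felkin–Anh controlled by both flanking centres in a matched sense (hydride anti to the C3 acetoxy group and anti to C14 on quaternary C1), giving the 2,3-syn alcohol without touching esters.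

Step 20
Reactants: 30 (2R)-C2 alcohol
Product: 31 C11 allylic alcohol
Conditions: Mg(OMe)2 (2 equiv), MeOH, 0 to 23 °C
Reagents that add atoms: none
Why: mild transesterification should remove the least hindered (allylic C11) acetate while the neopentyl-type C14 acetate and the silyl ether persist; any loss or migration of the C3 acetate is repaired in step 23.

Step 21
Reactants: 31 C11 allylic alcohol
Product: 32 C2,C9,C11-triol
Conditions: HF·pyridine, pyridine, THF, 0 to 23 °C
Reagents that add atoms: none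
Why: fluoride desilylation under buffered acidic conditions frees C9 without forming an alkoxide next to the lactone.

Step 22
Reactants: 32 C2,C9,C11-triol
Product: 33 C9 aldehyde / C11 enone
Conditions: TEMPO (30 mol%), PhI(OAc)2 (3 equiv), CH2Cl2, 23 °C
Reagents that add atoms: none
Why: TEMPO oxidation takes the primary C9 alcohol to the aldehyde and the allylic C11 alcohol to the enone but should leave the neopentyl secondary C2 alcohol.

Step 23
Reactants: 33 C9 aldehyde / C11 enone
Product: 34 keto aldehyde 2,3,14-triacetate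
Conditions: Ac2O, Et3N, DMAP, CH2Cl2, 23 °C
Reagents that add atoms: acetic anhydride (CC(=O)OC(C)=O)
Why: DMAP-catalysed acetylation of the hindered C2 hydroxyl completes the C2/C3/C14 acetates; the aldehyde has no α-hydrogen.

Step 24
Reactants: 34 keto aldehyde 2,3,14-triacetate
Product: 36 C10 bromide, via silyl dienol ether 35 (not isolated)
Conditions: TMSOTf, Et3N, CH2Cl2, −78 to 0 °C; then NBS, THF, −78 °C
Reagents that add atoms: N-bromosuccinimide (BrN1C(=O)CCC1=O)
Why: silyl enol ether formation can only occur toward C10 (C1 is quaternary, C12 is vinylic), and bromination of the cross-conjugated silyl dienol ether gives the α′-bromo ketone regiospecifically.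

Step 25
Reactants: 36 C10 bromide
Product: 37 macrocyclic enone
Conditions: SmI2 (2.2 equiv), THF, −78 °C, slow addition of 36 (final 2 mM); aqueous NH4Cl
Reagents that add atoms: none
Why: SmI2 Reformatsky-type aldol: reduction of the C–Br bond gives a samarium enolate that adds to the hindered C9 aldehyde and closes the eight-membered oxacycle and with it the ten-membered carbocycle; the chelated transition state and equilibration of the epimerisable C10 centre are expected to give the trans ring fusion with the 9S carbinol.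

Step 26
Reactants: 37 macrocyclic enone
Product: 38 saturated C11 ketone
Conditions: [(Ph3P)CuH]6 (0.5 equiv), wet benzene/THF, 23 °C
Reagents that add atoms: none
Why: copper hydride conjugate reduction saturates only the enone alkene and leaves the trisubstituted C5=C6 alkene and the esters.

Step 27
Reactants: 38 saturated C11 ketone
Product: 39 C11 iodomethyl carbinol
Conditions: CH2I2 (3 equiv), SmI2 (6 equiv), THF, 23 °C
Reagents that add atoms: diiodomethane (ICI)
Why: Imamoto iodomethylation under non-basic conditions; the samarium carbenoid should attack the ketone from the equatorial direction because the axial face is blocked by the 1,3-diaxial C15 methyl, giving the axial 11S alcohol.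

Step 28
Reactants: 39 C11 iodomethyl carbinol
Product: 41 6-deschloro Δ5 precursor, via 11,20-epoxide 40 (not isolated)
Conditions: CsOAc (5 equiv), DMF, 70 °C
Reagents that add atoms: cesium acetate (CC(=O)[O-].[Cs+])
Why: acetate closes the iodohydrin to the spiro-epoxide and reopens it by SN2 attack at the primary carbon C20, giving the tertiary C11 alcohol and the C20 acetate with C11 unchanged.

Step 29
Reactants: 41 6-deschloro Δ5 precursor
Product: 42 CNP0190959.1
Conditions: Ca(OCl)2, solid CO2, CH2Cl2/H2O, 0 °C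
Reagents that add atoms: calcium hypochlorite as HOCl ([Ca+2].[O-]Cl.[O-]Cl)
Why: ene-type allylic chlorination with HOCl: electrophilic chlorine should be delivered to C6 on the ring face opposite the carbocyclic bridge and C16 loses a proton, giving the 6S chloride and the C5(16) exomethylene.

**Compound list**

1 | (S)-2,2-dimethyl-1,3-dioxolane-4-carbaldehyde | O=C[C@@H]1COC(C)(C)O1 | starting material
2 | (1S)-1-[(4S)-2,2-dimethyl-1,3-dioxolan-4-yl]-2-ethoxyprop-2-en-1-ol (enol ether adduct) | CCOC(=C)[C@H]([C@@H]1COC(C)(C)O1)O | intermediate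
3 | (1S)-1-[(4S)-2,2-dimethyl-1,3-dioxolan-4-yl]-1-hydroxypropan-2-one | CC(=O)[C@H]([C@@H]1COC(C)(C)O1)O | intermediate
4 | methyl 3-methylbut-2-enoate | COC(=O)C=C(C)C | starting material
5 | methyl 2-diazo-3-methylbut-3-enoate | COC(=O)C(=[N+]=[N-])C(C)=C | intermediate
6 | methyl 2-{(1S)-1-[(4S)-2,2-dimethyl-1,3-dioxolan-4-yl]-2-oxopropoxy}-3-methylbut-3-enoate (both C8 epimers) | CC(=O)[C@H]([C@@H]1COC(C)(C)O1)OC(C(C)=C)C(=O)OC | intermediate
7 | 4-methoxybenzyl alcohol | COc1ccc(CO)cc1 | starting material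
8 | (E)-1,2-dichlorovinyl 4-methoxybenzyl ether | COc1ccc(CO/C(Cl)=C\Cl)cc1 | intermediate
9 | lithium [(4-methoxybenzyl)oxy]acetylide | [Li]C#COCc1ccc(OC)cc1 | intermediate
10 | open-chain hydroxy ester (tertiary propargylic alcohol from 9 and the ketone of 6; C5 S) | COC(=O)C(C(C)=C)O[C@@H]([C@@H]1COC(C)(C)O1)[C@@](C)(O)C#COCc1ccc(OC)cc1 | intermediate
11 | (5S,6S)-5-[(4S)-2,2-dimethyl-1,3-dioxolan-4-yl]-6-{[(4-methoxybenzyl)oxy]ethynyl}-6-methyl-3-(prop-1-en-2-yl)-1,4-dioxan-2-one | O=C1O[C@@](C)(C#COCc3ccc(OC)cc3)[C@H]([C@@H]2COC(C)(C)O2)OC1C(C)=C | intermediate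
12 | (5S,6S)-5-[(4S)-2,2-dimethyl-1,3-dioxolan-4-yl]-6-{(Z)-2-[(4-methoxybenzyl)oxy]ethenyl}-6-methyl-3-(prop-1-en-2-yl)-1,4-dioxan-2-one | O=C1O[C@@](C)(/C=C\OCc3ccc(OC)cc3)[C@H]([C@@H]2COC(C)(C)O2)OC1C(C)=C | intermediate
13 | trimethylsilyl ketene acetal of 12 | C[Si](C)(C)OC1=C(C(C)=C)O[C@@H]([C@@H]2COC(C)(C)O2)[C@](C)(/C=C\OCc3ccc(OC)cc3)O1 | intermediate
14 | trimethylsilyl ester of 15 | CC1[C@H]([C@@H]2COC(C)(C)O2)O[C@](C(C)=C)(C(=O)O[Si](C)(C)C)[C@@H](OCc3ccc(OC)cc3)C=1 | intermediate
15 | (2S,3S,6R)-6-[(4S)-2,2-dimethyl-1,3-dioxolan-4-yl]-3-[(4-methoxybenzyl)oxy]-5-methyl-2-(prop-1-en-2-yl)-3,6-dihydro-2H-pyran-2-carboxylic acid | CC1[C@H]([C@@H]2COC(C)(C)O2)O[C@](C(C)=C)(C(=O)O)[C@@H](OCc3ccc(OC)cc3)C=1 | intermediate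
16 | C9 primary alcohol (CO2H of 15 reduced to CH2OH) | CC1[C@H]([C@@H]2COC(C)(C)O2)O[C@](C(C)=C)(CO)[C@@H](OCc3ccc(OC)cc3)C=1 | intermediate
17 | C9 tert-butyldiphenylsilyl ether of 16 | CC1[C@H]([C@@H]2COC(C)(C)O2)O[C@](C(C)=C)(CO[Si](c2ccccc2)(c2ccccc2)C(C)(C)C)[C@@H](OCc3ccc(OC)cc3)C=1 | intermediate
18 | B-alkyl-9-borabicyclo[3.3.1]nonane from 17 (boron on C19; C17 epimers) | CC1[C@H]([C@@H]2COC(C)(C)O2)O[C@](C(C)CB2C4CCCC2CCC4)(CO[Si](c2ccccc2)(c2ccccc2)C(C)(C)C)[C@@H](OCc3ccc(OC)cc3)C=1 | intermediate
19 | C19 primary alcohol (isopropenyl of 17 turned into CH(CH3)CH2OH; C17 epimers) | CC1[C@H]([C@@H]2COC(C)(C)O2)O[C@](C(C)CO)(CO[Si](c2ccccc2)(c2ccccc2)C(C)(C)C)[C@@H](OCc3ccc(OC)cc3)C=1 | intermediate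
20 | C7,C19-diol (19 without the PMB group; C17 epimers) | CC1[C@H]([C@@H]2COC(C)(C)O2)O[C@](C(C)CO)(CO[Si](c2ccccc2)(c2ccccc2)C(C)(C)C)[C@@H](O)C=1 | intermediate
21 | cis-fused γ-lactone as C17 epimer mixture | CC1[C@H]([C@@H]2COC(C)(C)O2)O[C@]3(C(C)C(=O)O[C@H]3C=1)CO[Si](c1ccccc1)(c1ccccc1)C(C)(C)C | intermediate
22 | cis-fused γ-lactone (C19 carbonyl, ring oxygen on C7, 17R methyl; dioxolane on C4; C9 OTBDPS) | CC1[C@H]([C@@H]2COC(C)(C)O2)O[C@]3([C@@H](C)C(=O)O[C@H]3C=1)CO[Si](c1ccccc1)(c1ccccc1)C(C)(C)C | intermediate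
23 | C2,C3-diol (22 without the acetonide) | CC1[C@H]([C@@H](O)CO)O[C@]3([C@@H](C)C(=O)O[C@H]3C=1)CO[Si](c1ccccc1)(c1ccccc1)C(C)(C)C | intermediate
24 | C2 aldehyde (α-hydroxy aldehyde) | CC1[C@H]([C@@H](O)C=O)O[C@]3([C@@H](C)C(=O)O[C@H]3C=1)CO[Si](c1ccccc1)(c1ccccc1)C(C)(C)C | intermediate
25 | C2 isopropenyl carbinol (C2 epimers) | CC1[C@H]([C@@H](O)C(O)C(C)=C)O[C@]3([C@@H](C)C(=O)O[C@H]3C=1)CO[Si](c1ccccc1)(c1ccccc1)C(C)(C)C | intermediate
26 | α′-hydroxy enone (C3 OH, C2 ketone, C1(C15)=C10) | CC1[C@H]([C@@H](O)C(=O)C(C)=C)O[C@]3([C@@H](C)C(=O)O[C@H]3C=1)CO[Si](c1ccccc1)(c1ccccc1)C(C)(C)C | intermediate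
27 | (1E,3E)-buta-1,3-diene-1,4-diyl diacetate | CC(=O)O/C=C/C=C/OC(C)=O | starting material
28 | Diels–Alder adduct (ring A cyclohexene with 1R quaternary methyl, 11S and 14S acetates; C2 ketone, C3 OH) | CC1[C@H]([C@@H](O)C(=O)[C@]2(C)C[C@H](OC(C)=O)C=C[C@@H]2OC(C)=O)O[C@]3([C@@H](C)C(=O)O[C@H]3C=1)CO[Si](c1ccccc1)(c1ccccc1)C(C)(C)C | intermediate
29 | C3 acetate of 28 | CC1[C@H]([C@@H](OC(C)=O)C(=O)[C@]2(C)C[C@H](OC(C)=O)C=C[C@@H]2OC(C)=O)O[C@]3([C@@H](C)C(=O)O[C@H]3C=1)CO[Si](c1ccccc1)(c1ccccc1)C(C)(C)C | intermediate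
30 | (2R)-C2 alcohol of 29 | CC1[C@H]([C@@H](OC(C)=O)[C@H](O)[C@]2(C)C[C@H](OC(C)=O)C=C[C@@H]2OC(C)=O)O[C@]3([C@@H](C)C(=O)O[C@H]3C=1)CO[Si](c1ccccc1)(c1ccccc1)C(C)(C)C | intermediate
31 | C11 allylic alcohol (C11 acetate of 30 cleaved) | CC1[C@H]([C@@H](OC(C)=O)[C@H](O)[C@]2(C)C[C@H](O)C=C[C@@H]2OC(C)=O)O[C@]3([C@@H](C)C(=O)O[C@H]3C=1)CO[Si](c1ccccc1)(c1ccccc1)C(C)(C)C | intermediate
32 | C2,C9,C11-triol (31 without the silyl group) | CC1[C@H]([C@@H](OC(C)=O)[C@H](O)[C@]2(C)C[C@H](O)C=C[C@@H]2OC(C)=O)O[C@]3([C@@H](C)C(=O)O[C@H]3C=1)CO | intermediate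
33 | C9 aldehyde / C11 enone with free C2 OH | CC1[C@H]([C@@H](OC(C)=O)[C@H](O)[C@]2(C)CC(=O)C=C[C@@H]2OC(C)=O)O[C@]3([C@@H](C)C(=O)O[C@H]3C=1)C=O | intermediate
34 | keto aldehyde 2,3,14-triacetate | CC1[C@H]([C@@H](OC(C)=O)[C@H](OC(C)=O)[C@]2(C)CC(=O)C=C[C@@H]2OC(C)=O)O[C@]3([C@@H](C)C(=O)O[C@H]3C=1)C=O | intermediate
35 | trimethylsilyl dienol ether of 34 (C10=C11–OSiMe3) | CC1[C@H]([C@@H](OC(C)=O)[C@H](OC(C)=O)[C@]2(C)C=C(O[Si](C)(C)C)C=C[C@@H]2OC(C)=O)O[C@]3([C@@H](C)C(=O)O[C@H]3C=1)C=O | intermediate
36 | C10 bromide of 34 (C10 epimers) | CC1[C@H]([C@@H](OC(C)=O)[C@H](OC(C)=O)[C@]2(C)C(Br)C(=O)C=C[C@@H]2OC(C)=O)O[C@]3([C@@H](C)C(=O)O[C@H]3C=1)C=O | intermediate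
37 | macrocyclic enone (9S OH, 10S, C11 ketone, C12=C13) | CC1[C@H]2O[C@]3([C@@H](C)C(=O)O[C@H]3C=1)[C@@H](O)[C@H]1C(=O)C=C[C@H](OC(C)=O)[C@]1(C)[C@@H](OC(C)=O)[C@@H]2OC(C)=O | intermediate
38 | saturated C11 ketone | CC1[C@H]2O[C@]3([C@@H](C)C(=O)O[C@H]3C=1)[C@@H](O)[C@H]1C(=O)CC[C@H](OC(C)=O)[C@]1(C)[C@@H](OC(C)=O)[C@@H]2OC(C)=O | intermediate
39 | C11 iodomethyl carbinol (11S) | CC1[C@H]2O[C@]3([C@@H](C)C(=O)O[C@H]3C=1)[C@@H](O)[C@H]1[C@](O)(CI)CC[C@H](OC(C)=O)[C@]1(C)[C@@H](OC(C)=O)[C@@H]2OC(C)=O | intermediate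
40 | 11,20-epoxide | CC1[C@H]2O[C@]3([C@@H](C)C(=O)O[C@H]3C=1)[C@@H](O)[C@H]1[C@]4(CO4)CC[C@H](OC(C)=O)[C@]1(C)[C@@H](OC(C)=O)[C@@H]2OC(C)=O | intermediate
41 | 6-deschloro Δ5 precursor (C5=C6 with C16 methyl; 11-OH, 20-OAc) | CC1[C@H]2O[C@]3([C@@H](C)C(=O)O[C@H]3C=1)[C@@H](O)[C@H]1[C@](O)(COC(C)=O)CC[C@H](OC(C)=O)[C@]1(C)[C@@H](OC(C)=O)[C@@H]2OC(C)=O | intermediate
42 | CNP0190959.1 | C=C1[C@H]2O[C@]3([C@@H](C)C(=O)O[C@H]3[C@H]1Cl)[C@@H](O)[C@H]1[C@](O)(COC(C)=O)CC[C@H](OC(C)=O)[C@]1(C)[C@@H](OC(C)=O)[C@@H]2OC(C)=O | target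

**Totals.** 29 steps in all. Longest linear sequence: 27 steps (steps 1, 3 and 5–29, from compound 1); steps 2 and 4 are side branches.

**Three steps most likely to fail**

Step 17 (Diels–Alder). The facial selectivity may be poor, because the α-methyl enone may react through the s-trans as well as the s-cis conformer of the magnesium chelate, which lead to opposite configurations at C1; the acetoxy diene may also add slowly. Fallback: from hydroxy enone 26, the C3 hydroxyl is acetylated (Ac2O, pyridine) to give acetoxy enone F1, which no longer chelates. The cycloaddition with diene 27 is then run under reagent control with a chiral oxazaborolidinium Lewis acid (triflimide-activated diphenylprolinol o-tolylboronate, the enantiomer chosen to match), so that the catalyst selects the face. The product is C3 acetate 29, where the route is rejoined.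

Step 25 (SmI2 ring closure). The bromide may undergo intermolecular aldol coupling instead of ring closure, excess reductant may cleave the γ-acetoxy enone, and the aldehyde face may be attacked in the wrong sense. Fallback: from keto aldehyde 34, soft enolisation with TBSOTf and Et3N gives the isolable tert-butyldimethylsilyl dienol ether F2. An intramolecular Mukaiyama aldol reaction (BF3·OEt2, CH2Cl2, −78 °C, high dilution, open transition state, no reductant) then closes the ring, and aqueous work-up returns macrocyclic enone 37.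

Step 29 (ene chlorination). Chlorine may add across the alkene instead of substituting, the proton may be lost from C4 instead of C16, attack may come from the hindered face, or hypochlorite may oxidise the C9 carbinol. Fallback: from 41, photooxygenation (O2, tetraphenylporphyrin, visible light, CH2Cl2; Schenck ene reaction) gives the C6 allylic hydroperoxide F3 with the C5(16) exomethylene already in place. Dehydration with Ac2O and pyridine at 0 °C gives the C6 enone F4. Luche reduction (NaBH4, CeCl3·7H2O) from the open face gives the 6-epi allylic alcohol F5, and Appel chlorination (PPh3, CCl4) with inversion at C6 gives target 42.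

**Further compounds**

F1 | step 17 | acetoxy enone (C3 acetate of 26) | CC1[C@H]([C@@H](OC(C)=O)C(=O)C(C)=C)O[C@]3([C@@H](C)C(=O)O[C@H]3C=1)CO[Si](c1ccccc1)(c1ccccc1)C(C)(C)C
F2 | step 25 | tert-butyldimethylsilyl dienol ether of 34 | CC1[C@H]([C@@H](OC(C)=O)[C@H](OC(C)=O)[C@]2(C)C=C(O[Si](C)(C)C(C)(C)C)C=C[C@@H]2OC(C)=O)O[C@]3([C@@H](C)C(=O)O[C@H]3C=1)C=O
F3 | step 29 | C6 allylic hydroperoxide with C5(16) exomethylene | C=C1[C@H]2O[C@]3([C@@H](C)C(=O)O[C@H]3[C@H]1OO)[C@@H](O)[C@H]1[C@](O)(COC(C)=O)CC[C@H](OC(C)=O)[C@]1(C)[C@@H](OC(C)=O)[C@@H]2OC(C)=O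
F4 | step 29 | C6 enone with C5(16) exomethylene | C=C1[C@H]2O[C@]3([C@@H](C)C(=O)O[C@H]3C1=O)[C@@H](O)[C@H]1[C@](O)(COC(C)=O)CC[C@H](OC(C)=O)[C@]1(C)[C@@H](OC(C)=O)[C@@H]2OC(C)=O
F5 | step 29 | 6-epi allylic alcohol | C=C1[C@H]2O[C@]3([C@@H](C)C(=O)O[C@H]3[C@@H]1O)[C@@H](O)[C@H]1[C@](O)(COC(C)=O)CC[C@H](OC(C)=O)[C@]1(C)[C@@H](OC(C)=O)[C@@H]2OC(C)=O
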